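## Retrosynthetic overview

- Numbering: C1 furanone C=O, C2=C3 furanone alkene, C4=C5 Z-alkene (methyl on C4), C6 lactone O–CH, C7 ring fusion, C8 tiglate carbon, C9 carbinol, C10 quaternary C–O, C11 C(OH), C12 lactone C=O, C13 CH2Cl.
- Feature: the 3(2H)-furanone ring O–C10–C1(=O)–C2=C3 that bridges the ten-membered carbocycle C1–C10 is a masked C1 ynone (C2≡C3) with a free C10 hydroxyl. C1–C2 is therefore cut to a C2 iodoalkyne and a C1 aldehyde on quaternary C10, closed by an alkynylchromium addition.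
- Aldehyde 30 is assembled at C7–C8 by an indium Barbier allylation of C8 aldehyde 10 (C9, C10 from (S)-glyceraldehyde acetonide) with bromomethyl enoate 22 (C6 from an asymmetric alkynylation of the enynal). This pairing is chosen because the syn C7/C8, anti C8/C9 and C6-controlled C7 relationships are the normal preferences of these two partners.
- Ring order: γ-lactone C6–O–C12 (step 17), ten-membered carbocycle (step 21), furanone (step 24); the C11/C13 chlorohydrin comes last by epoxidation and HCl opening.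

Key step: step 21

Remark (assumption): in step 10 the (S,S)-ProPhenol ligand is taken to deliver the alkynyl group to the Si face of enal 14 (6R alcohol); if its facial bias is the opposite one, the (R,R)-ligand is used in its place and nothing else changes.

## Route

Step 1
Reactants: 1 (S)-glyceraldehyde acetonide; 2 ethyl 2-[bis(2,2,2-trifluoroethoxy)phosphoryl]propanoate
Product: 3 ethyl (Z)-3-[(4R)-2,2-dimethyl-1,3-dioxolan-4-yl]-2-methylprop-2-enoate
Conditions: KN(SiMe3)2, 18-crown-6, THF, −78 °C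
Reagents that add atoms: none
Why: Still–Gennari olefination, in which the electron-poor phosphonate and the crown-complexed potassium ion make elimination from the first-formed adduct fast, so the trisubstituted alkene should form with C8 cis to the ester (Z) while the C8 stereocentre is untouched at −78 °C.

Step 2
Reactants: 3 ethyl (Z)-3-[(4R)-2,2-dimethyl-1,3-dioxolan-4-yl]-2-methylprop-2-enoate
Product: 4 (Z)-3-[(4R)-2,2-dimethyl-1,3-dioxolan-4-yl]-2-methylprop-2-en-1-ol
Conditions: i-Bu2AlH (2.5 equiv), CH2Cl2, −78 °C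
Reagents that add atoms: none
Why: aluminium hydride 1,2-reduction of the enoate gives the Z allylic alcohol (future C1) without touching the acetal or the alkene geometry.

Step 3
Reactants: 4 (Z)-3-[(4R)-2,2-dimethyl-1,3-dioxolan-4-yl]-2-methylprop-2-en-1-ol
Product: 5 (4R)-4-[(Z)-3-(4-methoxybenzyloxy)-2-methylprop-1-enyl]-2,2-dimethyl-1,3-dioxolane
Conditions: NaH, PMBCl, Bu4NI (cat.), THF/DMF, 0 °C to rt
Reagents that add atoms: 4-methoxybenzyl chloride COc1ccc(CCl)cc1
Why: Williamson ether synthesis on an unhindered primary alkoxide installs the C1 protecting group that is later removed oxidatively in the presence of silyl ethers.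

Step 4
Reactants: 5 (4R)-4-[(Z)-3-(4-methoxybenzyloxy)-2-methylprop-1-enyl]-2,2-dimethyl-1,3-dioxolane
Product: 6 (2R,3S)-3-[(4S)-2,2-dimethyl-1,3-dioxolan-4-yl]-1-(4-methoxybenzyloxy)-2-methylpropane-2,3-diol
Conditions: OsO4 (3 mol%), N-methylmorpholine N-oxide, acetone/H2O, rt
Reagents that add atoms: N-methylmorpholine N-oxide C[N+]1([O-])CCOCC1; water O
Why: Upjohn dihydroxylation, in which syn addition to the Z alkene fixes the C9/C10 relationship and OsO4 attacks the face anti to the allylic C8–O bond of the conformer with C8–H eclipsing the alkene (1,3-allylic strain), which should give 9S and 10R.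

Step 5
Reactants: 6 (2R,3S)-3-[(4S)-2,2-dimethyl-1,3-dioxolan-4-yl]-1-(4-methoxybenzyloxy)-2-methylpropane-2,3-diol
Product: 8 C9-OTBS/C10-OTES bis-silyl ether of 6, via C9 mono-TBS ether 7 (not isolated)
Conditions: TBSOTf (1.05 equiv), 2,6-lutidine, CH2Cl2, −78 °C; then TESOTf (1.5 equiv), 0 °C to rt
Reagents that add atoms: tert-butyldimethylsilyl triflate CC(C)(C)[Si](C)(C)OS(=O)(=O)C(F)(F)F; triethylsilyl triflate CC[Si](CC)(CC)OS(=O)(=O)C(F)(F)F
Why: silylation with silyl triflates, in which the secondary C9 hydroxyl reacts first at low temperature and the tertiary C10 hydroxyl then takes the smaller, later acid-labile triethylsilyl group.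

Step 6
Reactants: 8 C9-OTBS/C10-OTES bis-silyl ether of 6
Product: 9 (2S,3S,4R)-3-(tert-butyldimethylsilyloxy)-5-(4-methoxybenzyloxy)-4-methyl-4-(triethylsilyloxy)pentane-1,2-diol
Conditions: CuCl2·2H2O, MeCN, 0 °C
Reagents that add atoms: none
Why: Lewis-acid hydrolysis of a terminal isopropylidene acetal, mild enough to leave the hindered silyl ethers and the PMB ether in place.

Step 7
Reactants: 9 (2S,3S,4R)-3-(tert-butyldimethylsilyloxy)-5-(4-methoxybenzyloxy)-4-methyl-4-(triethylsilyloxy)pentane-1,2-diol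
Product: 10 (2R,3R)-2-(tert-butyldimethylsilyloxy)-4-(4-methoxybenzyloxy)-3-methyl-3-(triethylsilyloxy)butanal
Conditions: NaIO4, THF/pH 7 buffer, 0 °C
Reagents that add atoms: none
Why: periodate glycol cleavage (Malaprade reaction) removes C7 and gives the C8 aldehyde under neutral conditions that should not epimerise the α-silyloxy centre C9.

Step 8
Reactants: 11 (Z)-3-methylpent-2-en-4-yn-1-ol
Product: 13 (Z)-3-methyl-5-(trimethylsilyl)pent-2-en-4-yn-1-ol, via O,C-bis(trimethylsilyl) derivative 12 (not isolated)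
Conditions: n-BuLi (2.2 equiv), THF, −78 to 0 °C; Me3SiCl (2.3 equiv); then 1 M HCl, rt
Reagents that add atoms: chlorotrimethylsilane C[Si](C)(C)Cl
Why: silylation of the alkoxide/acetylide dianion followed by dilute-acid hydrolysis, which cleaves only the O–Si bond because an alkynyl C–Si bond is stable to acid.

Step 9
Reactants: 13 (Z)-3-methyl-5-(trimethylsilyl)pent-2-en-4-yn-1-ol
Product: 14 (Z)-3-methyl-5-(trimethylsilyl)pent-2-en-4-ynal
Conditions: MnO2 (excess), CH2Cl2, rt; used at once
Reagents that add atoms: none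
Why: allylic alcohol oxidation on MnO2 is neutral and should keep the Z geometry of the β,β-disubstituted enal.

Step 10
Reactants: 14 (Z)-3-methyl-5-(trimethylsilyl)pent-2-en-4-ynal; 15 methyl propiolate
Product: 16 methyl (4R,5Z)-4-hydroxy-6-methyl-8-(trimethylsilyl)oct-5-ene-2,7-diynoate
Conditions: (S,S)-ProPhenol (10 mol%), Me2Zn (3 equiv), Ph3PO (20 mol%), toluene, 0 °C
Reagents that add atoms: none
Why: zinc–ProPhenol catalysed asymmetric alkynylation, in which the dinuclear zinc complex binds the enal and the zinc acetylide of 15 and delivers it to one aldehyde face to set C6 (R), the silyl cap keeping the enyne C–H out of the reaction.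

Step 11
Reactants: 16 methyl (4R,5Z)-4-hydroxy-6-methyl-8-(trimethylsilyl)oct-5-ene-2,7-diynoate
Product: 18 methyl (2Z,4R,5Z)-4-hydroxy-2-iodo-6-methyl-8-(trimethylsilyl)octa-2,5-dien-7-ynoate, via cyclic vinylalanate 17 (not isolated)
Conditions: NaAlH2(OCH2CH2OCH3)2 (Red-Al, 1.6 equiv), THF, −78 °C; then I2, −78 to −20 °C
Reagents that add atoms: iodine II; NaAlH2(OCH2CH2OCH3)2 [Na+].COCCO[AlH2-]OCCOC (its sodium, aluminium and alkoxy groups stay only in 17)
Why: hydroxyl-directed trans-hydroalumination puts hydride on C7 and aluminium on C11 within a five-membered alanate, and iodinolysis with retention should leave iodine on C11 cis to C6.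

Step 12
Reactants: 18 methyl (2Z,4R,5Z)-4-hydroxy-2-iodo-6-methyl-8-(trimethylsilyl)octa-2,5-dien-7-ynoate
Product: 19 methyl (2Z,4R,5Z)-2-iodo-6-methyl-4-(triethylsilyloxy)-8-(trimethylsilyl)octa-2,5-dien-7-ynoate
Conditions: Et3SiCl, imidazole, CH2Cl2, 0 °C
Reagents that add atoms: chlorotriethylsilane CC[Si](Cl)(CC)CC
Why: standard silylation masks the C6 hydroxyl, which would otherwise cyclise onto the allylic bromide made in step 14.

Step 13
Reactants: 19 methyl (2Z,4R,5Z)-2-iodo-6-methyl-4-(triethylsilyloxy)-8-(trimethylsilyl)octa-2,5-dien-7-ynoate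
Product: 20 methyl (2E,4R,5Z)-2-(hydroxymethyl)-6-methyl-4-(triethylsilyloxy)-8-(trimethylsilyl)octa-2,5-dien-7-ynoate
Conditions: Bu3SnCH2OH (1.5 equiv), Pd(PPh3)4 (5 mol%), 1,4-dioxane, 90 °C
Reagents that add atoms: (tributylstannyl)methanol CCCC[Sn](CO)(CCCC)CCCC
Why: Stille coupling, with oxidative addition of the palladium catalyst into the α-iodo enoate C–I bond and hydroxymethyl transfer with retention of alkene geometry, brings in C13 cis to C6.

Step 14
Reactants: 20 methyl (2E,4R,5Z)-2-(hydroxymethyl)-6-methyl-4-(triethylsilyloxy)-8-(trimethylsilyl)octa-2,5-dien-7-ynoate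
Product: 22 methyl (2Z,4R,5Z)-2-(bromomethyl)-6-methyl-4-(triethylsilyloxy)-8-(trimethylsilyl)octa-2,5-dien-7-ynoate, via allylic mesylate 21 (not isolated)
Conditions: MsCl, Et3N, CH2Cl2, −20 °C; then LiBr, THF, 0 °C
Reagents that add atoms: methanesulfonyl chloride CS(=O)(=O)Cl (its atoms stay only in 21); lithium bromide [Li+].[Br-]
Why: sulfonylation followed by SN2 (Finkelstein-type) displacement at the primary allylic carbon gives the thermodynamically preferred Z-2-(bromomethyl)enoate without touching C6.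

Step 15
Reactants: 10 (2R,3R)-2-(tert-butyldimethylsilyloxy)-4-(4-methoxybenzyloxy)-3-methyl-3-(triethylsilyloxy)butanal; 22 methyl (2Z,4R,5Z)-2-(bromomethyl)-6-methyl-4-(triethylsilyloxy)-8-(trimethylsilyl)octa-2,5-dien-7-ynoate
Product: 24 open-chain C8 alcohol (6R,7R,8S,9S,10R) with the C11=C13 acrylate methyl ester, via allylindium dibromide 23 (not isolated)
Conditions: In powder (1.5 equiv), THF/H2O (2:1), rt
Reagents that add atoms: indium [In] (stays only in 23)
Why: indium-mediated Barbier allylation, in which the allylindium keeps C6 cis to its CH2–In arm so that a chair (Zimmerman–Traxler) transition state gives the syn C7/C8 adduct, the aldehyde is attacked anti to the C9 silyloxy group (Felkin–Anh), and C7 forms anti to the C6–O bond with C6–H eclipsing the alkene, three preferences that reinforce one another.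

Step 16
Reactants: 24 open-chain C8 alcohol (6R,7R,8S,9S,10R)
Product: 25 C8 tiglate of 24 (6R,7R,8S,9S,10R)
Conditions: tiglic anhydride (3 equiv), DMAP, Et3N, CH2Cl2, rt to 40 °C
Reagents that add atoms: tiglic anhydride C/C=C(\C)C(=O)OC(=O)/C(C)=C/C
Why: DMAP-catalysed acyl transfer to the only free hydroxyl, done before the lactone is closed so that C8 cannot compete with C6 for the C12 ester.

Step 17
Reactants: 25 C8 tiglate of 24
Product: 27 trans 6,12-lactone (6R,7S,8S,9S,10R) bearing C8 tiglate/C9-OTBS/C10-OTES/C1-OPMB, via C6 hydroxy ester 26 (not isolated)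
Conditions: PPTS (0.3 equiv), MeOH/CH2Cl2, 0 °C; then CSA (0.1 equiv), CH2Cl2, rt
Reagents that add atoms: none
Why: acid-catalysed desilylation cleaves the secondary allylic triethylsilyl ether much faster than the tertiary C10 silyl ether or the hindered TBS ether, and the freed C6 hydroxyl lactonises onto the C12 methyl ester to the trans-disubstituted α-methylene-γ-butyrolactone without change at any stereocentre.

Step 18
Reactants: 27 trans 6,12-lactone with C2 trimethylsilyl alkyne
Product: 28 iodoalkyne lactone (6R,7S,8S,9S,10R)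
Conditions: N-iodosuccinimide (1.3 equiv), AgNO3 (10 mol%), DMF, rt, dark
Reagents that add atoms: N-iodosuccinimide O=C1CCC(=O)N1I
Why: silver-catalysed iododesilylation of an alkynylsilane through a silver acetylide, neutral towards the lactone, tiglate, silyl ethers and PMB ether.

Step 19
Reactants: 28 iodoalkyne lactone
Product: 29 C1 primary alcohol (6R,7S,8S,9S,10R)
Conditions: DDQ (1.5 equiv), CH2Cl2/pH 7 buffer, 0 °C
Reagents that add atoms: none
Why: oxidative cleavage of the PMB ether (hydride abstraction by DDQ and hydrolysis of the oxocarbenium ion) frees only the C1 hydroxyl.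

Step 20
Reactants: 29 C1 primary alcohol
Product: 30 iodoalkyne C1 aldehyde (6R,7S,8S,9S,10S)
Conditions: Dess–Martin periodinane, NaHCO3, CH2Cl2, 0 °C to rt
Reagents that add atoms: none
Why: Dess–Martin oxidation gives the aldehyde on quaternary C10, which has no α-hydrogen and so cannot enolise or epimerise.

Step 21
Reactants: 30 iodoalkyne C1 aldehyde
Product: 32 ten-membered cyclic propargylic alcohol (6R,7S,8S,9S,10R) as both C1 epimers, via alkynylchromium dichloride 31 (not isolated)
Conditions: CrCl2 (10 equiv), NiCl2 (0.1 equiv), THF, rt, 30 added over 12 h to a final 0.002 M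
Reagents that add atoms: chromium dichloride Cl[Cr]Cl (chromium and chloride stay only in 31)
Why: Two equivalents of divalent chromium reduce the C2–I bond (helped by zerovalent nickel formed from NiCl2, which inserts into C–I and transmetalates) to give the trivalent alkynylchromium 31, which adds to the C1 aldehyde and forms the C1–C2 bond. The closest known reaction type is the Nozaki–Hiyama–Kishi coupling of alkynyl iodides with aldehydes, used intramolecularly to close ten-membered enediyne carbocycles. The ten-membered ring C1–C10 closes by exo attack on the aldehyde carbon (10-exo-trig), and the Z C4=C5 alkene holds C3 and C6 on the same side so that the alkyne terminus is turned back towards C1. The new stereocentre C1 is not controlled, and both epimers are carried forward because step 22 removes it. The step needs chemoselective addition to the hindered aldehyde in the presence of the lactone, the tiglate and the exo-methylene acceptor, which the weakly basic, ester-inert organochromium reagent and the absence of an α-hydrogen at C10 should secure. High dilution should suppress intermolecular coupling.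

Step 22
Reactants: 32 ten-membered cyclic propargylic alcohol
Product: 33 cyclic ynone (6R,7S,8S,9S,10S)
Conditions: Dess–Martin periodinane, NaHCO3, CH2Cl2, 0 °C
Reagents that add atoms: none
Why: Dess–Martin oxidation converges both C1 epimers to the single C1 ynone under buffered, non-nucleophilic conditions.

Step 23
Reactants: 33 cyclic ynone
Product: 34 C10 hydroxy ynone (6R,7S,8S,9S,10S)
Conditions: HF·pyridine, pyridine, THF, 0 °C
Reagents that add atoms: none
Why: fluoride-mediated desilylation removes the triethylsilyl ether much faster than the hindered secondary TBS ether at C9, so only the C10 hydroxyl is freed.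

Step 24
Reactants: 34 C10 hydroxy ynone
Product: 35 9-O-TBS furanone (6R,7S,8S,9S,10S)
Conditions: Ph3PAuNTf2 (5 mol%), CH2Cl2, rt
Reagents that add atoms: none
Why: gold-catalysed intramolecular hydroalkoxylation, in which monovalent gold activates C2≡C3, the C10 hydroxyl attacks C3 in a 5-endo-dig closure and protodeauration gives the 3(2H)-furanone, the silyl group on O9 excluding a six-membered alternative (any furanone already formed in step 23 is the same product).

Step 25
Reactants: 35 9-O-TBS furanone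
Product: 36 11,13-epoxide (6R,7S,8S,9S,10S,11R)
Conditions: t-BuOOH (in decane, 2 equiv), DBU, CH2Cl2, 0 °C
Reagents that add atoms: tert-butyl hydroperoxide CC(C)(C)OO
Why: Weitz–Scheffer nucleophilic epoxidation, in which the peroxide adds to C13 of the exo-methylene lactone (the most electrophilic and least hindered acceptor, the tiglate and the β-alkoxy dienone being far less reactive) and the enolate closes onto oxygen from the C11 face anti to the C7–C8 bond, which should set 11R.

Step 26
Reactants: 36 11,13-epoxide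
Product: 37 9-O-TBS chlorohydrin (6R,7S,8S,9S,10S,11S)
Conditions: HCl (1 M in Et2O, 2 equiv), CH2Cl2, 0 °C
Reagents that add atoms: hydrogen chloride Cl
Why: acid-promoted SN2 opening of the spiro-epoxide by chloride at primary C13 (quaternary C11 next to the carbonyl cannot be attacked) keeps the C11–O bond, the descriptor changing to S only through the priority of CH2Cl.

Step 27
Reactants: 37 9-O-TBS chlorohydrin
Product: 38 CNP0272644.2 (target)
Conditions: HF·pyridine, THF, 0 °C to rt
Reagents that add atoms: none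
Why: fluoride desilylation in an acidic, non-basic medium frees the C9 hydroxyl without the base-induced 8-to-9 tiglate migration or re-closure of the chlorohydrin.

## Compound list

1 | (S)-glyceraldehyde acetonide, (4S)-2,2-dimethyl-1,3-dioxolane-4-carbaldehyde | O=C[C@@H]1COC(C)(C)O1 | starting material
2 | ethyl 2-[bis(2,2,2-trifluoroethoxy)phosphoryl]propanoate | CCOC(=O)C(C)P(=O)(OCC(F)(F)F)OCC(F)(F)F | starting material
3 | ethyl (Z)-3-[(4R)-2,2-dimethyl-1,3-dioxolan-4-yl]-2-methylprop-2-enoate | CCOC(=O)/C(C)=C\[C@@H]1COC(C)(C)O1 | intermediate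
4 | (Z)-3-[(4R)-2,2-dimethyl-1,3-dioxolan-4-yl]-2-methylprop-2-en-1-ol | OC/C(C)=C\[C@@H]1COC(C)(C)O1 | intermediate
5 | (4R)-4-[(Z)-3-(4-methoxybenzyloxy)-2-methylprop-1-enyl]-2,2-dimethyl-1,3-dioxolane | COc1ccc(COC/C(C)=C\[C@@H]2COC(C)(C)O2)cc1 | intermediate
6 | (2R,3S)-3-[(4S)-2,2-dimethyl-1,3-dioxolan-4-yl]-1-(4-methoxybenzyloxy)-2-methylpropane-2,3-diol | COc1ccc(COC[C@@](C)(O)[C@@H](O)[C@@H]2COC(C)(C)O2)cc1 | intermediate
7 | (2R,3S)-3-(tert-butyldimethylsilyloxy)-3-[(4S)-2,2-dimethyl-1,3-dioxolan-4-yl]-1-(4-methoxybenzyloxy)-2-methylpropan-2-ol | COc1ccc(COC[C@@](C)(O)[C@@H](O[Si](C)(C)C(C)(C)C)[C@@H]2COC(C)(C)O2)cc1 | intermediate (not isolated)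
8 | (4S)-4-[(1S,2R)-1-(tert-butyldimethylsilyloxy)-3-(4-methoxybenzyloxy)-2-methyl-2-(triethylsilyloxy)propyl]-2,2-dimethyl-1,3-dioxolane | COc1ccc(COC[C@@](C)(O[Si](CC)(CC)CC)[C@@H](O[Si](C)(C)C(C)(C)C)[C@@H]2COC(C)(C)O2)cc1 | intermediate
9 | (2S,3S,4R)-3-(tert-butyldimethylsilyloxy)-5-(4-methoxybenzyloxy)-4-methyl-4-(triethylsilyloxy)pentane-1,2-diol | COc1ccc(COC[C@@](C)(O[Si](CC)(CC)CC)[C@@H](O[Si](C)(C)C(C)(C)C)[C@@H](O)CO)cc1 | intermediate
10 | (2R,3R)-2-(tert-butyldimethylsilyloxy)-4-(4-methoxybenzyloxy)-3-methyl-3-(triethylsilyloxy)butanal (C8 aldehyde) | COc1ccc(COC[C@@](C)(O[Si](CC)(CC)CC)[C@@H](O[Si](C)(C)C(C)(C)C)C=O)cc1 | intermediate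
11 | (Z)-3-methylpent-2-en-4-yn-1-ol | C#C/C(C)=C\CO | starting material
12 | trimethyl{[(Z)-3-methyl-5-(trimethylsilyl)pent-2-en-4-yn-1-yl]oxy}silane | C[Si](C)(C)C#C/C(C)=C\CO[Si](C)(C)C | intermediate (not isolated)
13 | (Z)-3-methyl-5-(trimethylsilyl)pent-2-en-4-yn-1-ol | C[Si](C)(C)C#C/C(C)=C\CO | intermediate
14 | (Z)-3-methyl-5-(trimethylsilyl)pent-2-en-4-ynal | C[Si](C)(C)C#C/C(C)=C\C=O | intermediate
15 | methyl propiolate | C#CC(=O)OC | starting material
16 | methyl (4R,5Z)-4-hydroxy-6-methyl-8-(trimethylsilyl)oct-5-ene-2,7-diynoate | COC(=O)C#C[C@H](O)/C=C(/C)C#C[Si](C)(C)C | intermediate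
17 | sodium cyclic vinylalanate (O6–Al–C11 five-membered ring, two 2-methoxyethoxy groups on aluminium) | COC(=O)C1=C[C@@H](/C=C(/C)C#C[Si](C)(C)C)O[Al-]1(OCCOC)OCCOC.[Na+] | intermediate (not isolated)
18 | methyl (2Z,4R,5Z)-4-hydroxy-2-iodo-6-methyl-8-(trimethylsilyl)octa-2,5-dien-7-ynoate | COC(=O)/C(I)=C/[C@H](O)/C=C(/C)C#C[Si](C)(C)C | intermediate
19 | methyl (2Z,4R,5Z)-2-iodo-6-methyl-4-(triethylsilyloxy)-8-(trimethylsilyl)octa-2,5-dien-7-ynoate | COC(=O)/C(I)=C/[C@H](O[Si](CC)(CC)CC)/C=C(/C)C#C[Si](C)(C)C | intermediate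
20 | methyl (2E,4R,5Z)-2-(hydroxymethyl)-6-methyl-4-(triethylsilyloxy)-8-(trimethylsilyl)octa-2,5-dien-7-ynoate | COC(=O)/C(CO)=C/[C@H](O[Si](CC)(CC)CC)/C=C(/C)C#C[Si](C)(C)C | intermediate
21 | methyl (2E,4R,5Z)-2-(methanesulfonyloxymethyl)-6-methyl-4-(triethylsilyloxy)-8-(trimethylsilyl)octa-2,5-dien-7-ynoate | COC(=O)/C(COS(C)(=O)=O)=C/[C@H](O[Si](CC)(CC)CC)/C=C(/C)C#C[Si](C)(C)C | intermediate (not isolated)
22 | methyl (2Z,4R,5Z)-2-(bromomethyl)-6-methyl-4-(triethylsilyloxy)-8-(trimethylsilyl)octa-2,5-dien-7-ynoate | COC(=O)/C(CBr)=C/[C@H](O[Si](CC)(CC)CC)/C=C(/C)C#C[Si](C)(C)C | intermediate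
23 | allylindium dibromide from 22 (In on C13) | COC(=O)/C(C[In](Br)Br)=C/[C@H](O[Si](CC)(CC)CC)/C=C(/C)C#C[Si](C)(C)C | intermediate (not isolated)
24 | open-chain C8 alcohol (6R,7R,8S,9S,10R): methyl ester of the C11=C13 acrylate, C6 OTES, C8 OH, C9 OTBS, C10 OTES, C1 OPMB, C2 SiMe3 | O[C@H]([C@H](O[Si](C)(C)C(C)(C)C)[C@@](C)(COCc1ccc(OC)cc1)O[Si](CC)(CC)CC)[C@@H](C(=C)C(=O)OC)[C@@H](/C=C(/C)C#C[Si](C)(C)C)O[Si](CC)(CC)CC | intermediate
25 | C8 tiglate of 24 (6R,7R,8S,9S,10R) | C/C=C(\C)C(=O)O[C@H]([C@H](O[Si](C)(C)C(C)(C)C)[C@@](C)(COCc1ccc(OC)cc1)O[Si](CC)(CC)CC)[C@@H](C(=C)C(=O)OC)[C@@H](/C=C(/C)C#C[Si](C)(C)C)O[Si](CC)(CC)CC | intermediate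
26 | C6 hydroxy ester (6R,7S,8S,9S,10R): 25 without the C6 silyl group | C/C=C(\C)C(=O)O[C@H]([C@H](O[Si](C)(C)C(C)(C)C)[C@@](C)(COCc1ccc(OC)cc1)O[Si](CC)(CC)CC)[C@@H](C(=C)C(=O)OC)[C@@H](/C=C(/C)C#C[Si](C)(C)C)O | intermediate (not isolated)
27 | trans α-methylene 6,12-lactone (6R,7S,8S,9S,10R): C8 tiglate, C9 OTBS, C10 OTES, C1 OPMB, C2 SiMe3 | C/C=C(\C)C(=O)O[C@H]([C@H](O[Si](C)(C)C(C)(C)C)[C@@](C)(COCc1ccc(OC)cc1)O[Si](CC)(CC)CC)[C@@H]1[C@@H](/C=C(/C)C#C[Si](C)(C)C)OC(=O)C1=C | intermediate
28 | iodoalkyne lactone (6R,7S,8S,9S,10R): as 27 with iodine on C2 | C/C=C(\C)C(=O)O[C@H]([C@H](O[Si](C)(C)C(C)(C)C)[C@@](C)(COCc1ccc(OC)cc1)O[Si](CC)(CC)CC)[C@@H]1[C@@H](/C=C(/C)C#CI)OC(=O)C1=C | intermediate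
29 | C1 primary alcohol (6R,7S,8S,9S,10R): as 28 with C1 OH | C/C=C(\C)C(=O)O[C@H]([C@H](O[Si](C)(C)C(C)(C)C)[C@@](C)(CO)O[Si](CC)(CC)CC)[C@@H]1[C@@H](/C=C(/C)C#CI)OC(=O)C1=C | intermediate
30 | iodoalkyne C1 aldehyde (6R,7S,8S,9S,10S): exo-methylene lactone, C8 tiglate, C9 OTBS, C10 OTES | C/C=C(\C)C(=O)O[C@H]([C@H](O[Si](C)(C)C(C)(C)C)[C@@](C)(C=O)O[Si](CC)(CC)CC)[C@@H]1[C@@H](/C=C(/C)C#CI)OC(=O)C1=C | intermediate
31 | alkynylchromium dichloride from 30 (trivalent chromium on C2) | C/C=C(\C)C(=O)O[C@H]([C@H](O[Si](C)(C)C(C)(C)C)[C@@](C)(C=O)O[Si](CC)(CC)CC)[C@@H]1[C@@H](/C=C(/C)C#C[Cr](Cl)Cl)OC(=O)C1=C | intermediate (not isolated)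
32 | ten-membered cyclic propargylic alcohol (6R,7S,8S,9S,10R; C1 both epimers) | C/C=C(\C)C(=O)O[C@H]1[C@@H]2[C@@H](/C=C(/C)C#CC(O)[C@@](C)(O[Si](CC)(CC)CC)[C@H]1O[Si](C)(C)C(C)(C)C)OC(=O)C2=C | intermediate
33 | cyclic C1 ynone (6R,7S,8S,9S,10S) | C/C=C(\C)C(=O)O[C@H]1[C@@H]2[C@@H](/C=C(/C)C#CC(=O)[C@@](C)(O[Si](CC)(CC)CC)[C@H]1O[Si](C)(C)C(C)(C)C)OC(=O)C2=C | intermediate
34 | C10 hydroxy ynone (6R,7S,8S,9S,10S) | C/C=C(\C)C(=O)O[C@H]1[C@@H]2[C@@H](/C=C(/C)C#CC(=O)[C@@](C)(O)[C@H]1O[Si](C)(C)C(C)(C)C)OC(=O)C2=C | intermediate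
35 | 9-O-TBS furanone with exo-methylene lactone (6R,7S,8S,9S,10S) | C/C=C(\C)C(=O)O[C@H]1[C@@H]2[C@@H](/C=C(/C)C3=CC(=O)[C@@](C)(O3)[C@H]1O[Si](C)(C)C(C)(C)C)OC(=O)C2=C | intermediate
36 | 9-O-TBS 11,13-epoxide (6R,7S,8S,9S,10S,11R) | C/C=C(\C)C(=O)O[C@H]1[C@@H]2[C@@H](/C=C(/C)C3=CC(=O)[C@@](C)(O3)[C@H]1O[Si](C)(C)C(C)(C)C)OC(=O)[C@]24CO4 | intermediate
37 | 9-O-TBS chlorohydrin (6R,7S,8S,9S,10S,11S) | C/C=C(\C)C(=O)O[C@H]1[C@@H]2[C@@H](/C=C(/C)C3=CC(=O)[C@@](C)(O3)[C@H]1O[Si](C)(C)C(C)(C)C)OC(=O)[C@]2(O)CCl | intermediate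
38 | CNP0272644.2 (6R,7S,8S,9S,10S,11S) | C/C=C(\C)C(=O)O[C@H]1[C@@H]2[C@@H](/C=C(/C)C3=CC(=O)[C@@](C)(O3)[C@H]1O)OC(=O)[C@]2(O)CCl | target

## Step count and risks

Total step count: 27. Longest linear sequence: 20 steps (steps 1–7 or 8–14, then 15–27).

Steps most likely to fail:

1. Step 21 (key ring closure). Intermolecular coupling to dimers and oligomers may outrun closure of the strained ten-membered ene-yne ring, and the alkynylchromium species may be protonated before it finds the hindered aldehyde. Fallback, setting out from 27 and returning at 32: the alkynyl silyl group of 27 would be removed with catalytic AgNO3 in aqueous acetone to give the terminal alkyne lactone F1. DDQ would then give the C1 alcohol F2, and Dess–Martin oxidation the terminal-alkyne aldehyde F3. The same C1–C2 bond would be closed not by metal insertion into a C–I bond but by deprotonating the alkyne of F3 with LiN(SiMe3)2 in the presence of CeCl3 (THF, −78 °C, high dilution). This cerium acetylide closure is known for ten-membered enediyne rings, and it would give 32.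

2. Step 15 (fragment union). Coupling of two hindered partners may be slow, so that the allylindium species is hydrolysed, the C6 silyl ether is lost in the aqueous medium, or the facial preferences are only partly expressed. Fallback, setting out from 22 (with 10) and returning at 24: 22 would be converted with Bu3SnSnBu3 and catalytic Pd(PPh3)4 into the allylstannane F4. BF3·OEt2 in CH2Cl2 at −78 °C would then promote its addition to 10 through an open, antiperiplanar transition state under anhydrous conditions. That mode is syn-selective for γ-substituted allylstannanes and keeps Felkin–Anh control at C8, so it would give 24.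

3. Step 25 (epoxidation). The peroxide may add to the furanone dienone or the tiglate as well, the adduct may fail to close, or facial selectivity at C11 may be poor on the bridged macrocycle. Fallback, setting out from 35 and returning at 36: catalytic OsO4 with N-methylmorpholine N-oxide would dihydroxylate the exo-methylene group from its open face to give the C11,C13 diol F5. Selective mesylation of the primary hydroxyl (MsCl, 2,4,6-collidine) would give the C13 mesylate F6, and DBU would close the tertiary alkoxide onto C13 to the same epoxide 36.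

## Further compounds

F1 | step 21 | terminal alkyne lactone (27 without the C2 silyl group) | C/C=C(\C)C(=O)O[C@H]([C@H](O[Si](C)(C)C(C)(C)C)[C@@](C)(COCc1ccc(OC)cc1)O[Si](CC)(CC)CC)[C@@H]1[C@@H](/C=C(/C)C#C)OC(=O)C1=C
F2 | step 21 | terminal alkyne C1 alcohol | C/C=C(\C)C(=O)O[C@H]([C@H](O[Si](C)(C)C(C)(C)C)[C@@](C)(CO)O[Si](CC)(CC)CC)[C@@H]1[C@@H](/C=C(/C)C#C)OC(=O)C1=C
F3 | step 21 | terminal alkyne C1 aldehyde | C/C=C(\C)C(=O)O[C@H]([C@H](O[Si](C)(C)C(C)(C)C)[C@@](C)(C=O)O[Si](CC)(CC)CC)[C@@H]1[C@@H](/C=C(/C)C#C)OC(=O)C1=C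
F4 | step 15 | allylstannane, methyl (2Z,4R,5Z)-6-methyl-2-(tributylstannylmethyl)-4-(triethylsilyloxy)-8-(trimethylsilyl)octa-2,5-dien-7-ynoate | COC(=O)/C(C[Sn](CCCC)(CCCC)CCCC)=C/[C@H](O[Si](CC)(CC)CC)/C=C(/C)C#C[Si](C)(C)C
F5 | step 25 | 9-O-TBS C11,C13 diol (11R) | C/C=C(\C)C(=O)O[C@H]1[C@@H]2[C@@H](/C=C(/C)C3=CC(=O)[C@@](C)(O3)[C@H]1O[Si](C)(C)C(C)(C)C)OC(=O)[C@]2(O)CO
F6 | step 25 | 9-O-TBS C13 mesylate of F5 | C/C=C(\C)C(=O)O[C@H]1[C@@H]2[C@@H](/C=C(/C)C3=CC(=O)[C@@](C)(O3)[C@H]1O[Si](C)(C)C(C)(C)C)OC(=O)[C@]2(O)COS(C)(=O)=O
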